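**Retrosynthetic overview**
- Target 19 ⇐ MOM ether 18 ⇐ bis(1,1-dimethylallyl) ether 16 by two aromatic Claisen shifts (prenyl C–C bonds at C6 and C8) ⇐ 5,7-difluoroisoflavone 13 by exchange of both fluorines for 2-methylbut-3-en-2-yloxy groups.
- 13 ⇐ hydroxymethylene ketone 11 by intramolecular SNAr forming O1–C8a. The pyranone (ring C) is the only ring built; rings A and B are bought as 6 and 1.
- 11 ⇐ deoxybenzoin 8 (C-formylation supplies C2) ⇐ benzylzinc reagent 7 + 2,4,6-trifluorobenzoyl chloride 6 (Negishi acylation, C3–C4 bond).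
- Feature: on ring A the oxygens at C8a (O1), C5 and C7 lie ortho, ortho and para to the carbon that carries the C4 carbonyl. These are the fluorine positions of a 2,4,6-trifluorobenzoyl group, so each oxygen can enter by SNAr, and the C6 and C8 prenyl groups then come from the C5 and C7 oxygens by [3,3] shift.

Key step: step 6

Remark: the target has no stereocentre and no hindered axis, so it is achiral; "single enantiomer" is taken as the one constitution drawn and no asymmetric step is needed.

**Step 1**
Reactants: 1 4-hydroxy-2-methoxybenzaldehyde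
Product: 2 2-methoxy-4-(methoxymethoxy)benzaldehyde
Conditions: MOMCl, iPr2NEt, CH2Cl2, 0 °C → rt
Reagents that add atoms: chloromethyl methyl ether, COCCl
Why: O-alkylation of the acidic para-formyl phenol by the α-chloro ether (MOM protection) gives a base-stable acetal, needed because a free 4-OH would quench the organozinc, the amide base and the alkoxide used later.

**Step 2**
Reactants: 2 2-methoxy-4-(methoxymethoxy)benzaldehyde
Product: 3 [2-methoxy-4-(methoxymethoxy)phenyl]methanol
Conditions: NaBH4, MeOH, 0 °C
Reagents that add atoms: none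
Why: Borohydride reduction of the aryl aldehyde to the benzylic alcohol, to which the acetal and the methyl ether are inert.

**Step 3**
Reactants: 3 [2-methoxy-4-(methoxymethoxy)phenyl]methanol
Product: 5 1-(chloromethyl)-2-methoxy-4-(methoxymethoxy)benzene, via benzylic mesylate 4 (not isolated)
Conditions: MsCl, Et3N, LiCl, THF, 0 °C → rt; short aqueous work-up, crude chloride used at once
Reagents that add atoms: methanesulfonyl chloride, CS(=O)(=O)Cl (mesyl group of 4); lithium chloride, [Li+].[Cl-] (chlorine of 5)
Why: Mesylation followed by chloride displacement at the donor-activated benzylic carbon; the amine-buffered medium spares the acid-labile MOM group, and the sensitive chloride is carried on without chromatography.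

**Step 4**
Reactants: 5 1-(chloromethyl)-2-methoxy-4-(methoxymethoxy)benzene; 6 2,4,6-trifluorobenzoyl chloride
Product: 8 2-[2-methoxy-4-(methoxymethoxy)phenyl]-1-(2,4,6-trifluorophenyl)ethan-1-one, via benzylzinc chloride 7 (not isolated)
Conditions: Zn dust (activated), LiCl, THF, 25 °C; then 6, Pd(PPh3)4 (3 mol %), THF, 0 °C → rt
Reagents that add atoms: none
Why: LiCl-assisted zinc insertion into the benzylic C–Cl bond gives a benzylzinc reagent that tolerates the acetal, and its palladium-catalysed Negishi acylation forms the CH2–C(=O) bond under neutral conditions, so the SNAr-prone trifluoroarene meets no base or nucleophile.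

**Step 5**
Reactants: 8 2-[2-methoxy-4-(methoxymethoxy)phenyl]-1-(2,4,6-trifluorophenyl)ethan-1-one; 9 2,2,2-trifluoroethyl formate
Product: 11 (Z)-3-hydroxy-2-[2-methoxy-4-(methoxymethoxy)phenyl]-1-(2,4,6-trifluorophenyl)prop-2-en-1-one, via lithium enolate 10 (not isolated)
Conditions: LiHMDS (2.2 equiv), THF, −78 °C; 9, −78 → −20 °C; AcOH quench at −20 °C
Reagents that add atoms: none
Why: Crossed Claisen condensation (C-formylation) of the preformed lithium enolate with the reactive trifluoroethyl ester installs the carbon that becomes C2 at low temperature; the weakly nucleophilic trifluoroethoxide leaves the fluorinated ring alone, and the second equivalent of amide base takes up the acidic product so that conversion should not stall.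

**Step 6**
Reactants: 11 (Z)-3-hydroxy-2-[2-methoxy-4-(methoxymethoxy)phenyl]-1-(2,4,6-trifluorophenyl)prop-2-en-1-one
Product: 13 5,7-difluoro-3-[2-methoxy-4-(methoxymethoxy)phenyl]chromen-4-one, via potassium enolate 12 (not isolated)
Conditions: K2CO3, DMF, rt → 40 °C
Reagents that add atoms: none
Why: Carbonate deprotonates the chelated enol to the potassium enolate 12, whose terminal oxygen adds to one ortho C–F carbon of the trifluorobenzoyl ring to give a Meisenheimer adduct with the charge carried by the ketone, and loss of fluoride forms the O1–C8a bond (intramolecular SNAr, addition–elimination). The closest known reaction type is the base-mediated cyclisation of ortho-fluoroaryl β-dicarbonyl enolates to chromones, the oxygen counterpart of quinolone formation from ortho-haloaroyl enamines. The pyranone is the only ring closed; it is a six-membered closure onto an sp2 carbon, 6-endo-trig with respect to the C4a=C8a π bond that relays the charge to the ketone (6-exo-trig if the other ring bond C8a=C8 is counted), with the reacting centres held coplanar and within reach. No stereocentre is formed. The step needs O- rather than C-arylation and a single substitution: attack through carbon or through the ketone oxygen would give a four-membered ring and cannot compete, the two ortho fluorines are equivalent so only one chromone can form, and carbonate and fluoride are too weak as nucleophiles to touch the C5 and C7 fluorines of the product, whose carbonyl is now a less activating vinylogous ester.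

**Step 7**
Reactants: 13 5,7-difluoro-3-[2-methoxy-4-(methoxymethoxy)phenyl]chromen-4-one; 14 2-methylbut-3-en-2-ol
Product: 16 3-[2-methoxy-4-(methoxymethoxy)phenyl]-5,7-bis[(2-methylbut-3-en-2-yl)oxy]chromen-4-one, via 5-fluoro-7-ether 15 (not isolated)
Conditions: KH (3.0 equiv), 14 (3.2 equiv), THF, 0 °C; then 13, 18-crown-6 (0.3 equiv), strictly anhydrous, 0 → 45 °C
Reagents that add atoms: none
Why: Twofold SNAr of a potassium alkoxide on carbonyl-activated aryl fluorides, expected first at C7 (para to C4=O, unhindered) and then at C5 (ortho to C4=O, helped by K+ bridging to the carbonyl oxygen); the two positions are meta to each other and to O1, so the first ether does not deactivate the second site by resonance, and addition of the bulky alkoxide at C2 should be reversible and cannot end in deformylation without water.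

**Step 8**
Reactants: 16 3-[2-methoxy-4-(methoxymethoxy)phenyl]-5,7-bis[(2-methylbut-3-en-2-yl)oxy]chromen-4-one
Product: 18 5,7-dihydroxy-3-[2-methoxy-4-(methoxymethoxy)phenyl]-6,8-bis(3-methylbut-2-enyl)chromen-4-one, via 6-prenyl-5-phenol 17 (not isolated)
Conditions: PhNEt2, 120 °C, Ar
Reagents that add atoms: none
Why: Two aromatic Claisen rearrangements ([3,3], with allyl inversion) turn each 1,1-dimethylallyl ether into a 3-methylbut-2-enyl group on an ortho carbon: the peri-compressed 5-ether can reach only C6 and should move first to give the chelated phenol 17, after which C8 is the one free ortho carbon for the 7-ether, while the amine solvent keeps the medium non-acidic so the new ortho-prenyl phenols do not close to chromans.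

**Step 9**
Reactants: 18 5,7-dihydroxy-3-[2-methoxy-4-(methoxymethoxy)phenyl]-6,8-bis(3-methylbut-2-enyl)chromen-4-one
Product: 19 5,7-dihydroxy-3-(4-hydroxy-2-methoxyphenyl)-6,8-bis(3-methylbut-2-enyl)chromen-4-one (CNP0189279.0)
Conditions: 3 M HCl (cat.), MeOH, 40 °C
Reagents that add atoms: none
Why: Acid-catalysed methanolysis of the aryl MOM acetal; dilute acid at mild temperature should leave the prenyl alkenes, the aryl methyl ether and the chromone untouched.

**Compound list**
1 | 4-hydroxy-2-methoxybenzaldehyde | COc1cc(O)ccc1C=O | starting material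
2 | 2-methoxy-4-(methoxymethoxy)benzaldehyde | COCOc1ccc(C=O)c(OC)c1 | intermediate
3 | [2-methoxy-4-(methoxymethoxy)phenyl]methanol | COCOc1ccc(CO)c(OC)c1 | intermediate
4 | 2-methoxy-4-(methoxymethoxy)benzyl methanesulfonate (not isolated) | COCOc1ccc(COS(C)(=O)=O)c(OC)c1 | intermediate
5 | 1-(chloromethyl)-2-methoxy-4-(methoxymethoxy)benzene | COCOc1ccc(CCl)c(OC)c1 | intermediate
6 | 2,4,6-trifluorobenzoyl chloride | O=C(Cl)c1c(F)cc(F)cc1F | starting material
7 | [2-methoxy-4-(methoxymethoxy)benzyl]zinc chloride (not isolated) | COCOc1ccc(C[Zn]Cl)c(OC)c1 | intermediate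
8 | 2-[2-methoxy-4-(methoxymethoxy)phenyl]-1-(2,4,6-trifluorophenyl)ethan-1-one | COCOc1ccc(CC(=O)c2c(F)cc(F)cc2F)c(OC)c1 | intermediate
9 | 2,2,2-trifluoroethyl formate | O=COCC(F)(F)F | starting material
10 | lithium (Z)-enolate of 8 (not isolated) | [Li]O/C(=C\c1ccc(OCOC)cc1OC)c1c(F)cc(F)cc1F | intermediate
11 | (Z)-3-hydroxy-2-[2-methoxy-4-(methoxymethoxy)phenyl]-1-(2,4,6-trifluorophenyl)prop-2-en-1-one | O=C(c1c(F)cc(F)cc1F)/C(=C\O)c1ccc(OCOC)cc1OC | intermediate
12 | potassium enolate of 11 (not isolated) | O=C(c1c(F)cc(F)cc1F)/C(=C\[O-])c1ccc(OCOC)cc1OC.[K+] | intermediate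
13 | 5,7-difluoro-3-[2-methoxy-4-(methoxymethoxy)phenyl]chromen-4-one | COCOc1ccc(-c2coc3cc(F)cc(F)c3c2=O)c(OC)c1 | intermediate
14 | 2-methylbut-3-en-2-ol | CC(C)(O)C=C | starting material
15 | 5-fluoro-3-[2-methoxy-4-(methoxymethoxy)phenyl]-7-[(2-methylbut-3-en-2-yl)oxy]chromen-4-one (not isolated) | COCOc1ccc(-c2coc3cc(OC(C)(C)C=C)cc(F)c3c2=O)c(OC)c1 | intermediate
16 | 3-[2-methoxy-4-(methoxymethoxy)phenyl]-5,7-bis[(2-methylbut-3-en-2-yl)oxy]chromen-4-one | COCOc1ccc(-c2coc3cc(OC(C)(C)C=C)cc(OC(C)(C)C=C)c3c2=O)c(OC)c1 | intermediate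
17 | 5-hydroxy-3-[2-methoxy-4-(methoxymethoxy)phenyl]-6-(3-methylbut-2-enyl)-7-[(2-methylbut-3-en-2-yl)oxy]chromen-4-one (not isolated) | COCOc1ccc(-c2coc3cc(OC(C)(C)C=C)c(CC=C(C)C)c(O)c3c2=O)c(OC)c1 | intermediate
18 | 5,7-dihydroxy-3-[2-methoxy-4-(methoxymethoxy)phenyl]-6,8-bis(3-methylbut-2-enyl)chromen-4-one | COCOc1ccc(-c2coc3c(CC=C(C)C)c(O)c(CC=C(C)C)c(O)c3c2=O)c(OC)c1 | intermediate
19 | 5,7-dihydroxy-3-(4-hydroxy-2-methoxyphenyl)-6,8-bis(3-methylbut-2-enyl)chromen-4-one | COc1cc(O)ccc1-c1coc2c(CC=C(C)C)c(O)c(CC=C(C)C)c(O)c2c1=O | target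

**Step count**
Total: 9 steps. Longest linear sequence: 9 steps (1 → 19); 6, 9 and 14 are bought and enter directly.

**Steps most likely to fail**

1. Step 7. The hindered tertiary alkoxide may add at C2 and hold the pyranone open faster than it displaces the fluoride next to the carbonyl. The second substitution may also stall, or the first ether may rearrange early and leave a phenoxide that shuts down further SNAr. The fallback obtains the ethers by palladium-catalysed allylic etherification of phenols instead of SNAr, one at a time. It sets out from 13: sodium benzyloxide (BnOH, NaH, dry THF/DMF) exchanges both fluorines to give 5,7-bis(benzyloxy)-3-[2-methoxy-4-(methoxymethoxy)phenyl]chromen-4-one F1, and hydrogenolysis (H2, Pd/C, EtOAc) gives 5,7-dihydroxy-3-[2-methoxy-4-(methoxymethoxy)phenyl]chromen-4-one F2. Decarboxylative etherification with tert-butyl 2-methylbut-3-en-2-yl carbonate and Pd(PPh3)4 in THF should alkylate only the non-chelated 7-OH, giving 5-hydroxy-3-[2-methoxy-4-(methoxymethoxy)phenyl]-7-[(2-methylbut-3-en-2-yl)oxy]chromen-4-one F3. Heating in PhNEt2 should then move the allyl group to C8, the position favoured when the 5-OH is chelated, to give 5,7-dihydroxy-3-[2-methoxy-4-(methoxymethoxy)phenyl]-8-(3-methylbut-2-enyl)chromen-4-one F4. A second etherification of the 7-OH under the same palladium conditions gives 5-hydroxy-3-[2-methoxy-4-(methoxymethoxy)phenyl]-8-(3-methylbut-2-enyl)-7-[(2-methylbut-3-en-2-yl)oxy]chromen-4-one F5, whose only free ortho carbon is C6. A second heating returns the route at 18.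

2. Step 8. The 7-ether may rearrange to C6 before the 5-ether has moved. The 5-ether can then deliver its allyl group only to an occupied carbon, leading to a C6 gem-diallyl dienone or, after a Cope shift, a reversed allyl group at C8. Loss of isoprene from the tertiary ethers and closure of ortho-prenyl phenols to chromans are further drains. The fallback gives up sigmatropic delivery and installs both prenyl groups by cross-coupling. It sets out from 16: Pd(PPh3)4 and morpholine in THF transfer both tertiary allyl groups to the amine and give the diol F2 already described. NIS (2 equiv, DMF, 0 °C) should iodinate the two activated A-ring carbons to give 5,7-dihydroxy-6,8-diiodo-3-[2-methoxy-4-(methoxymethoxy)phenyl]chromen-4-one F6. MOMCl and NaH in DMF cap both phenols to give 6,8-diiodo-5,7-bis(methoxymethoxy)-3-[2-methoxy-4-(methoxymethoxy)phenyl]chromen-4-one F7. Twofold Stille coupling with tributyl(3-methylbut-2-enyl)stannane (Pd(PPh3)4, DMF, 90 °C) gives 5,7-bis(methoxymethoxy)-3-[2-methoxy-4-(methoxymethoxy)phenyl]-6,8-bis(3-methylbut-2-enyl)chromen-4-one F8. Removal of all three MOM groups under the conditions of step 9 returns the route at 19.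

3. Step 4 (with the labile chloride 5 from step 3). The very electron-rich benzylic chloride may ionise and oligomerise before or during zinc insertion, or homocouple on the metal (Wurtz coupling), so that too little benzylzinc reagent reaches the acylation. The fallback avoids any benzylic halide and forms the same CH2–aryl bond by ketone α-arylation. It sets out from 6: Negishi acylation with MeZnCl (Pd(PPh3)4 cat., THF) gives 1-(2,4,6-trifluorophenyl)ethan-1-one F9. Commercial 4-bromo-3-methoxyphenol is protected (MOMCl, iPr2NEt, CH2Cl2) as 1-bromo-2-methoxy-4-(methoxymethoxy)benzene F10. Palladium-catalysed α-arylation of F9 with F10 (Pd2(dba)3, Xantphos, K3PO4, toluene, 80 °C; a weak, non-nucleophilic base to spare the C–F bonds) returns the route at 8.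

**Further compounds**
F1 | step 7 | 5,7-bis(benzyloxy)-3-[2-methoxy-4-(methoxymethoxy)phenyl]chromen-4-one | COCOc1ccc(-c2coc3cc(OCc4ccccc4)cc(OCc5ccccc5)c3c2=O)c(OC)c1
F2 | step 7 | 5,7-dihydroxy-3-[2-methoxy-4-(methoxymethoxy)phenyl]chromen-4-one | COCOc1ccc(-c2coc3cc(O)cc(O)c3c2=O)c(OC)c1
F3 | step 7 | 5-hydroxy-3-[2-methoxy-4-(methoxymethoxy)phenyl]-7-[(2-methylbut-3-en-2-yl)oxy]chromen-4-one | COCOc1ccc(-c2coc3cc(OC(C)(C)C=C)cc(O)c3c2=O)c(OC)c1
F4 | step 7 | 5,7-dihydroxy-3-[2-methoxy-4-(methoxymethoxy)phenyl]-8-(3-methylbut-2-enyl)chromen-4-one | COCOc1ccc(-c2coc3c(CC=C(C)C)c(O)cc(O)c3c2=O)c(OC)c1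
F5 | step 7 | 5-hydroxy-3-[2-methoxy-4-(methoxymethoxy)phenyl]-8-(3-methylbut-2-enyl)-7-[(2-methylbut-3-en-2-yl)oxy]chromen-4-one | COCOc1ccc(-c2coc3c(CC=C(C)C)c(OC(C)(C)C=C)cc(O)c3c2=O)c(OC)c1
F6 | step 8 | 5,7-dihydroxy-6,8-diiodo-3-[2-methoxy-4-(methoxymethoxy)phenyl]chromen-4-one | COCOc1ccc(-c2coc3c(I)c(O)c(I)c(O)c3c2=O)c(OC)c1
F7 | step 8 | 6,8-diiodo-5,7-bis(methoxymethoxy)-3-[2-methoxy-4-(methoxymethoxy)phenyl]chromen-4-one | COCOc1ccc(-c2coc3c(I)c(OCOC)c(I)c(OCOC)c3c2=O)c(OC)c1
F8 | step 8 | 5,7-bis(methoxymethoxy)-3-[2-methoxy-4-(methoxymethoxy)phenyl]-6,8-bis(3-methylbut-2-enyl)chromen-4-one | COCOc1ccc(-c2coc3c(CC=C(C)C)c(OCOC)c(CC=C(C)C)c(OCOC)c3c2=O)c(OC)c1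
F9 | step 4 | 1-(2,4,6-trifluorophenyl)ethan-1-one | CC(=O)c1c(F)cc(F)cc1F
F10 | step 4 | 1-bromo-2-methoxy-4-(methoxymethoxy)benzene | COCOc1ccc(Br)c(OC)c1
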